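The tetrahydropyran (O1, C2–C6) is made by ring contraction. All six ring atoms are first held in an eight-membered (Z)-1,3-dioxocine acetal built from an (S,Z)-ene-1,5-diol and the C2 aldehyde. With BF3 the acetal ionises and a ring-contracting Prins closure forms C2–C3. The two surplus ring atoms (O and CH2) are expelled as the C3 hydroxymethyl arm, and the C4 cation is captured by 2,4-dihydroxy-6-methoxyacetophenone, which delivers ring A with its acetyl group. The step exploits the 1,3-relationship between O1 and the branch carbon on C3. The arm is then extended by Horner–Wadsworth–Emmons olefination and anti-SN2′ arylation, and the chalcone is made last.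

Key step: step 6

Remarks on the chemistry. TBS = tert-butyldimethylsilyl, TBSO = its ether; MOM = methoxymethyl, MOMO = its ether. Tetrahydropyran (oxane) numbering: O1, C2 (aryl), C3 (branch), C4 (ring A aryl), C5, C6 (arylethyl). Assumption: (R)-TRIP attacks the Re face of aliphatic aldehyde 3 as it does with other aldehydes, which gives the S alcohol; the antipodal acid would be used if the alcohol proved to be R. Alkynol 5 is used twice: for the ring (steps 3–8) and for the side-chain carbinol (steps 9–11).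

Step 1
Reactants: 1 tert-butyl(4-iodophenoxy)dimethylsilane; 2 allyl alcohol
Product: 3 3-[4-(TBSO)phenyl]propanal
Conditions: Pd(OAc)2 (2 mol %), Bu4NCl, NaHCO3, DMF, 40 °C
Reagents that add atoms: none
Why: Jeffery-type Heck arylation of allyl alcohol, in which aryl–palladium adds to the terminal alkene carbon and β-hydride elimination toward the carbinol gives an enol that tautomerises to the 3-arylpropanal.

Step 2
Reactants: 3 3-[4-(TBSO)phenyl]propanal; 4 allenylboronic acid pinacol ester
Product: 5 (3S)-1-[4-(TBSO)phenyl]hex-5-yn-3-ol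
Conditions: (R)-3,3′-bis(2,4,6-triisopropylphenyl)-1,1′-binaphthyl-2,2′-diyl hydrogen phosphate ((R)-TRIP, 10 mol %), 4 Å MS, toluene, 0 °C to rt; aqueous work-up
Reagents that add atoms: none
Why: Chiral phosphoric acid-catalysed propargylboration (SE2′ through a closed six-membered transition state) should add to the Re face of the aldehyde and set the S carbinol centre that becomes C6 of the ring and, through step 9, the side-chain carbinol.

Step 3
Reactants: 5 (3S)-1-[4-(TBSO)phenyl]hex-5-yn-3-ol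
Product: 6 (5S)-7-[4-(TBSO)phenyl]hept-2-yne-1,5-diol
Conditions: n-BuLi (2.2 equiv), THF, −78 °C; (CH2O)n, −78 °C to rt; NH4Cl (aq.)
Reagents that add atoms: paraformaldehyde (as formaldehyde), C=O
Why: The alkoxide/acetylide dianion adds through carbon to formaldehyde (acetylide addition to a carbonyl group) and the stereocentre is not touched.

Step 4
Reactants: 6 (5S)-7-[4-(TBSO)phenyl]hept-2-yne-1,5-diol
Product: 7 (2Z,5S)-7-[4-(TBSO)phenyl]hept-2-ene-1,5-diol
Conditions: H2 (1 atm), Pd/CaCO3 poisoned with Pb(OAc)2, quinoline, EtOAc, rt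
Reagents that add atoms: none
Why: Lindlar semihydrogenation adds H2 syn and stops at the Z-alkene that closure of an eight-membered ring requires.

Step 5
Reactants: 7 (2Z,5S)-7-[4-(TBSO)phenyl]hept-2-ene-1,5-diol; 8 4-(TBSO)benzaldehyde
Product: 9 (4S,6Z)-2-[4-(TBSO)phenyl]-4-{2-[4-(TBSO)phenyl]ethyl}-5,8-dihydro-4H-1,3-dioxocine (both epimers at the acetal carbon)
Conditions: pyridinium p-toluenesulfonate (10 mol %), benzene, reflux, Dean–Stark, 0.005 M
Reagents that add atoms: none
Why: Acid-catalysed acetalisation with azeotropic removal of water; the cis alkene holds the two hydroxyls close enough for eight-ring closure, high dilution suppresses oligomers, and the configuration of the acetal carbon is irrelevant because it becomes planar in step 6.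

Step 6
Reactants: 9 eight-membered acetal; 10 1-(2,4-dihydroxy-6-methoxyphenyl)ethanone (3 equiv)
Product: 12 1-{2,4-dihydroxy-6-methoxy-3-[(2S,3S,4R,6S)-3-(hydroxymethyl)-2-[4-(TBSO)phenyl]-6-{2-[4-(TBSO)phenyl]ethyl}oxan-4-yl]phenyl}ethanone (all-cis ring with axial CH2OH), via ring-opened oxocarbenium ion 11 (not isolated)
Conditions: BF3·OEt2 (2.5 equiv), CH2Cl2, −78 to −20 °C; NaHCO3 (aq.)
Reagents that add atoms: none
Why: Proposed new method: BF3 ionises the acetal C–O bond to the allylic oxygen and gives the (E)-aryl oxocarbenium ion 11, whose Z-alkene carbon C3 attacks C2 in a chair-like 6-endo-trig Prins closure, so that the eight-membered ring contracts to the tetrahydropyran while O and CH2 leave the ring as the C3 CH2O–BF3 arm, the resulting C4 cation is captured by arene 10 in a Friedel–Crafts step, and aqueous NaHCO3 then hydrolyses the B–O bond to the free CH2OH. The closest known reactions are the acetal- or α-acetoxy-ether-initiated Prins cyclisation of open-chain homoallylic ethers with Friedel–Crafts termination and the Lewis-acid ring contraction of cyclic vinyl acetals (1,3-dioxepins and 1,3-dioxocins) to tetrahydrofurans and tetrahydropyrans. C2 is set by the existing C6 centre through the chair in which the oxocarbenium aryl group and the C6 chain are both equatorial (2,6-cis); C3 is set by the Z geometry of the ring alkene, which places the arm axial; C4 is set by equatorial attack of the arene on the delocalised tetrahydropyranyl cation. The step needs the arene to react at its C3 (between the two hydroxyls) and not at C5, which should follow because the hydrogen-bonded acetyl group forces the methoxy methyl to lie over C5 while C3 is flanked only by hydroxyls. It also needs arene capture to outrun fluoride capture and 2-oxonia-Cope scrambling, which the threefold excess of 10 and the low temperature are meant to secure. Ionisation of the other acetal C–O bond should do no harm, because that oxocarbenium ion could only close a four- or five-membered ring and therefore returns to 9.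

Step 7
Reactants: 12 all-cis hydroxymethyl tetrahydropyran diphenol
Product: 13 1-{6-methoxy-2,4-bis(methoxymethoxy)-3-[(2S,3S,4R,6S)-3-(hydroxymethyl)-2-[4-(TBSO)phenyl]-6-{2-[4-(TBSO)phenyl]ethyl}oxan-4-yl]phenyl}ethanone
Conditions: NaH (2.05 equiv), THF, 0 °C; MOMCl (2.2 equiv), 0 °C to rt
Reagents that add atoms: chloromethyl methyl ether, COCCl
Why: Williamson etherification under stoichiometric control, in which two equivalents of NaH deprotonate only the two phenols (far more acidic than the primary alcohol) and the phenoxides are alkylated by MOMCl.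

Step 8
Reactants: 13 bis-MOM ether with axial CH2OH
Product: 15 (2S,3S,4R,6S)-4-[3-acetyl-4-methoxy-2,6-bis(methoxymethoxy)phenyl]-2-[4-(TBSO)phenyl]-6-{2-[4-(TBSO)phenyl]ethyl}oxane-3-carbaldehyde (all-equatorial), via axial aldehyde 14 (not isolated)
Conditions: Dess–Martin periodinane, NaHCO3, CH2Cl2, 0 °C to rt; Na2S2O3/NaHCO3 work-up; crude in dry toluene, DBU (0.2 equiv), rt
Reagents that add atoms: none
Why: Dess–Martin oxidation gives the axial aldehyde, and base-mediated enolisation (α-epimerisation) should move the formyl group to the equatorial position, which relieves its clash with the ortho substituents of the C4 aryl group and gives the all-equatorial ring of the target; any reversible retro-oxa-Michael opening would re-close to the same thermodynamic 2,6-cis ring without touching C6.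

Step 9
Reactants: 5 (3S)-1-[4-(TBSO)phenyl]hex-5-yn-3-ol
Product: 16 tert-butyl({(3S)-1-[4-(TBSO)phenyl]hex-5-yn-3-yl}oxy)dimethylsilane
Conditions: TBSCl, imidazole, DMF, rt
Reagents that add atoms: tert-butyldimethylsilyl chloride, CC(C)(C)[Si](C)(C)Cl
Why: Standard silylation of the secondary alcohol protects the carbinol that becomes the free hydroxyl of the side chain.

Step 10
Reactants: 16 silyl-protected alkynol
Product: 17 diethyl {(4S)-4-(TBSO)-6-[4-(TBSO)phenyl]hex-1-yn-1-yl}phosphonate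
Conditions: n-BuLi (1.05 equiv), THF, −78 °C; ClP(O)(OEt)2, −78 to 0 °C
Reagents that add atoms: diethyl chlorophosphate, CCOP(=O)(Cl)OCC
Why: Deprotonation of the terminal alkyne and phosphorylation of the lithium acetylide is the usual route to 1-alkynylphosphonates.

Step 11
Reactants: 17 alkynylphosphonate
Product: 18 diethyl {(4S)-4-(TBSO)-6-[4-(TBSO)phenyl]-2-oxohexyl}phosphonate
Conditions: AuCl(PPh3) (2 mol %), AgOTf (2 mol %), 1,4-dioxane/H2O 10:1, rt to 40 °C
Reagents that add atoms: water, O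
Why: Gold-catalysed hydration of the 1-alkynylphosphonate adds water to the alkyne carbon remote from phosphorus and tautomerisation gives the β-ketophosphonate.

Step 12
Reactants: 15 all-equatorial aldehyde; 18 β-ketophosphonate
Product: 19 (1E,5S)-1-{(2S,3S,4R,6S)-4-[3-acetyl-4-methoxy-2,6-bis(MOMO)phenyl]-2-[4-(TBSO)phenyl]-6-{2-[4-(TBSO)phenyl]ethyl}oxan-3-yl}-5-(TBSO)-7-[4-(TBSO)phenyl]hept-1-en-3-one
Conditions: LiCl, i-Pr2NEt, MeCN, rt
Reagents that add atoms: none
Why: Masamune–Roush Horner–Wadsworth–Emmons olefination gives the E-enone under conditions mild enough to leave the C3 centre and the aryl silyl ethers intact.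

Step 13
Reactants: 19 E-enone
Product: 20 the corresponding (1E,3R,5S)-hept-1-en-3-ol (enone carbonyl reduced to the R allylic alcohol, all else unchanged)
Conditions: (S)-2-methyl-CBS-oxazaborolidine (1.0 equiv), catecholborane (1.5 equiv), toluene, −78 °C; MeOH, then pH 7 buffer
Reagents that add atoms: none
Why: Corey–Bakshi–Shibata reduction, in which the alkenyl group acts as the large substituent so that the (S)-catalyst should give the R allylic alcohol, while the 2,6-dioxygenated aryl methyl ketone is too hindered to compete at −78 °C.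

Step 14
Reactants: 20 (3R)-allylic alcohol
Product: 21 the (1E,3R,5S)-hept-1-en-3-yl pyridine-2-carboxylate of 20
Conditions: picolinic acid, DCC, DMAP (cat.), CH2Cl2, rt
Reagents that add atoms: picolinic acid, OC(=O)c1ccccn1
Why: Steglich esterification installs the picolinate, the chelating leaving group for the next step.

Step 15
Reactants: 21 allylic picolinate; 22 (4-bromophenoxy)(tert-butyl)dimethylsilane
Product: 24 1-{3-[(2S,3R,4R,6S)-3-{(1S,2E,5S)-5-(TBSO)-1,7-bis[4-(TBSO)phenyl]hept-2-en-1-yl}-2-[4-(TBSO)phenyl]-6-{2-[4-(TBSO)phenyl]ethyl}oxan-4-yl]-6-methoxy-2,4-bis(MOMO)phenyl}ethanone, via arylmagnesium bromide 23 (not isolated)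
Conditions: 22, Mg, THF, rt (3 equiv of 23); CuBr·SMe2 (1.5 equiv), THF, −60 °C; then 21, −60 to 0 °C; NH4Cl (aq.)
Reagents that add atoms: none
Why: Copper-mediated anti-SN2′ substitution of the allylic picolinate by the aryl Grignard reagent, in which chelation by the picolinate directs γ-attack anti to the leaving group from the conformer with the carbinol hydrogen in the alkene plane, so that the R carbinol centre is transferred to the S benzylic centre and the E-alkene is formed, while the 2:1 ratio of 23 to CuBr leaves no free Grignard reagent to add to the hindered aryl ketone.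

Step 16
Reactants: 24 aryl ketone with complete side chain; 25 4-(methoxymethoxy)benzaldehyde
Product: 26 chalcone with ring A and ring B as MOM ethers, the side-chain carbinol as TBS ether and the four 4-hydroxyphenyl groups free
Conditions: KOH (50 % aq., excess), EtOH, rt; AcOH to pH 6 at 0 °C
Reagents that add atoms: none
Why: Claisen–Schmidt aldol condensation of the methyl ketone with the aldehyde gives the E-chalcone, and the same hydroxide cleaves the four base-labile aryl silyl ethers while the MOM ethers keep ring A from closing to a flavanone.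

Step 17
Reactants: 26 protected chalcone
Product: 27 target
Conditions: HCl (3 M aq.)/MeOH 1:5, rt, short reaction time; NaHCO3 (aq.)
Reagents that add atoms: none
Why: Acid-catalysed acetal and silyl ether methanolysis removes the three MOM groups and the secondary TBS group, and room temperature with a short reaction time is chosen to release the 2′-hydroxychalcone without flavanone closure.

Compound list
1 | tert-butyl(4-iodophenoxy)dimethylsilane | CC(C)(C)[Si](C)(C)Oc1ccc(I)cc1 | starting material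
2 | allyl alcohol | C=CCO | starting material
3 | 3-[4-(TBSO)phenyl]propanal | CC(C)(C)[Si](C)(C)Oc1ccc(CCC=O)cc1 | intermediate
4 | allenylboronic acid pinacol ester | C=C=CB1OC(C)(C)C(C)(C)O1 | starting material
5 | (3S)-1-[4-(TBSO)phenyl]hex-5-yn-3-ol | C#CC[C@@H](O)CCc1ccc(O[Si](C)(C)C(C)(C)C)cc1 | intermediate
6 | (5S)-7-[4-(TBSO)phenyl]hept-2-yne-1,5-diol | OCC#CC[C@@H](O)CCc1ccc(O[Si](C)(C)C(C)(C)C)cc1 | intermediate
7 | (2Z,5S)-7-[4-(TBSO)phenyl]hept-2-ene-1,5-diol | OC/C=C\C[C@@H](O)CCc1ccc(O[Si](C)(C)C(C)(C)C)cc1 | intermediate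
8 | 4-(TBSO)benzaldehyde | CC(C)(C)[Si](C)(C)Oc1ccc(C=O)cc1 | starting material
9 | (4S,6Z)-2-[4-(TBSO)phenyl]-4-{2-[4-(TBSO)phenyl]ethyl}-5,8-dihydro-4H-1,3-dioxocine (acetal carbon: both epimers) | CC(C)(C)[Si](C)(C)Oc1ccc(cc1)C2OC/C=C\C[C@H](CCc3ccc(O[Si](C)(C)C(C)(C)C)cc3)O2 | intermediate
10 | 1-(2,4-dihydroxy-6-methoxyphenyl)ethanone | CC(=O)c1c(O)cc(O)cc1OC | starting material
11 | ring-opened (E)-aryl oxocarbenium ion with the allylic oxygen bound to BF3 | F[B-](F)(F)OC/C=C\C[C@H](CCc1ccc(O[Si](C)(C)C(C)(C)C)cc1)[O+]=Cc1ccc(O[Si](C)(C)C(C)(C)C)cc1 | intermediate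
12 | 1-{2,4-dihydroxy-6-methoxy-3-[(2S,3S,4R,6S)-3-(hydroxymethyl)-2-[4-(TBSO)phenyl]-6-{2-[4-(TBSO)phenyl]ethyl}oxan-4-yl]phenyl}ethanone | COc1cc(O)c([C@@H]2C[C@H](CCc3ccc(O[Si](C)(C)C(C)(C)C)cc3)O[C@H](c3ccc(O[Si](C)(C)C(C)(C)C)cc3)[C@@H]2CO)c(O)c1C(C)=O | intermediate
13 | bis-MOM ether of 12 | COc1cc(OCOC)c([C@@H]2C[C@H](CCc3ccc(O[Si](C)(C)C(C)(C)C)cc3)O[C@H](c3ccc(O[Si](C)(C)C(C)(C)C)cc3)[C@@H]2CO)c(OCOC)c1C(C)=O | intermediate
14 | (2S,3R,4R,6S)-oxane-3-carbaldehyde with axial formyl group | COc1cc(OCOC)c([C@@H]2C[C@H](CCc3ccc(O[Si](C)(C)C(C)(C)C)cc3)O[C@H](c3ccc(O[Si](C)(C)C(C)(C)C)cc3)[C@@H]2C=O)c(OCOC)c1C(C)=O | intermediate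
15 | (2S,3S,4R,6S)-4-[3-acetyl-4-methoxy-2,6-bis(MOMO)phenyl]-2-[4-(TBSO)phenyl]-6-{2-[4-(TBSO)phenyl]ethyl}oxane-3-carbaldehyde (all-equatorial) | COc1cc(OCOC)c([C@@H]2C[C@H](CCc3ccc(O[Si](C)(C)C(C)(C)C)cc3)O[C@H](c3ccc(O[Si](C)(C)C(C)(C)C)cc3)[C@H]2C=O)c(OCOC)c1C(C)=O | intermediate
16 | tert-butyl({(3S)-1-[4-(TBSO)phenyl]hex-5-yn-3-yl}oxy)dimethylsilane | C#CC[C@@H](O[Si](C)(C)C(C)(C)C)CCc1ccc(O[Si](C)(C)C(C)(C)C)cc1 | intermediate
17 | diethyl {(4S)-4-(TBSO)-6-[4-(TBSO)phenyl]hex-1-yn-1-yl}phosphonate | CCOP(=O)(OCC)C#CC[C@@H](O[Si](C)(C)C(C)(C)C)CCc1ccc(O[Si](C)(C)C(C)(C)C)cc1 | intermediate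
18 | diethyl {(4S)-4-(TBSO)-6-[4-(TBSO)phenyl]-2-oxohexyl}phosphonate | CCOP(=O)(OCC)CC(=O)C[C@@H](O[Si](C)(C)C(C)(C)C)CCc1ccc(O[Si](C)(C)C(C)(C)C)cc1 | intermediate
19 | (1E,5S)-enone at C3 of the (2S,3S,4R,6S)-oxane | COc1cc(OCOC)c([C@@H]2C[C@H](CCc3ccc(O[Si](C)(C)C(C)(C)C)cc3)O[C@H](c3ccc(O[Si](C)(C)C(C)(C)C)cc3)[C@H]2/C=C/C(=O)C[C@@H](O[Si](C)(C)C(C)(C)C)CCc2ccc(O[Si](C)(C)C(C)(C)C)cc2)c(OCOC)c1C(C)=O | intermediate
20 | (1E,3R,5S)-allylic alcohol | COc1cc(OCOC)c([C@@H]2C[C@H](CCc3ccc(O[Si](C)(C)C(C)(C)C)cc3)O[C@H](c3ccc(O[Si](C)(C)C(C)(C)C)cc3)[C@H]2/C=C/[C@H](O)C[C@@H](O[Si](C)(C)C(C)(C)C)CCc2ccc(O[Si](C)(C)C(C)(C)C)cc2)c(OCOC)c1C(C)=O | intermediate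
21 | (1E,3R,5S)-allylic picolinate | COc1cc(OCOC)c([C@@H]2C[C@H](CCc3ccc(O[Si](C)(C)C(C)(C)C)cc3)O[C@H](c3ccc(O[Si](C)(C)C(C)(C)C)cc3)[C@H]2/C=C/[C@H](OC(=O)c2ccccn2)C[C@@H](O[Si](C)(C)C(C)(C)C)CCc2ccc(O[Si](C)(C)C(C)(C)C)cc2)c(OCOC)c1C(C)=O | intermediate
22 | (4-bromophenoxy)(tert-butyl)dimethylsilane | CC(C)(C)[Si](C)(C)Oc1ccc(Br)cc1 | starting material
23 | [4-(TBSO)phenyl]magnesium bromide | CC(C)(C)[Si](C)(C)Oc1ccc([Mg]Br)cc1 | intermediate
24 | (2S,3R,4R,6S)-oxane with the (1S,2E,5S) side chain, fully protected aryl methyl ketone | COc1cc(OCOC)c([C@@H]2C[C@H](CCc3ccc(O[Si](C)(C)C(C)(C)C)cc3)O[C@H](c3ccc(O[Si](C)(C)C(C)(C)C)cc3)[C@H]2[C@H](/C=C/C[C@@H](O[Si](C)(C)C(C)(C)C)CCc2ccc(O[Si](C)(C)C(C)(C)C)cc2)c2ccc(O[Si](C)(C)C(C)(C)C)cc2)c(OCOC)c1C(C)=O | intermediate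
25 | 4-(methoxymethoxy)benzaldehyde | COCOc1ccc(C=O)cc1 | starting material
26 | tris-MOM mono-TBS protected derivative of the target | COc1cc(OCOC)c([C@@H]2C[C@H](CCc3ccc(O)cc3)O[C@H](c3ccc(O)cc3)[C@H]2[C@H](/C=C/C[C@@H](O[Si](C)(C)C(C)(C)C)CCc2ccc(O)cc2)c2ccc(O)cc2)c(OCOC)c1C(=O)/C=C/c1ccc(OCOC)cc1 | intermediate
27 | target | COc1cc(O)c([C@@H]2C[C@H](CCc3ccc(O)cc3)O[C@H](c3ccc(O)cc3)[C@H]2[C@H](/C=C/C[C@@H](O)CCc2ccc(O)cc2)c2ccc(O)cc2)c(O)c1C(=O)/C=C/c1ccc(O)cc1 | target

Total step count: 17. Longest linear sequence: 14 steps (steps 1–8 and 12–17).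

Steps most likely to fail

Step 6 (Proposed new method). The cation may be captured by fluoride or lose a proton before the hindered arene arrives next to the axial arm. The arene may attack through its C5, or be deactivated by chelation of its hydroxy ketone to boron. Reversible 2-oxonia-Cope rearrangement of the oxocarbenium ion may scramble the alkene geometry and the C6 centre. Fallback with known chemistry, setting out from 6 and coming back at 15: alkyne-diol 6 is reduced with NaAlH2(OCH2CH2OMe)2 (THF, 0 °C to rt) to (2E,5S)-7-[4-(TBSO)phenyl]hept-2-ene-1,5-diol F1. Its primary hydroxyl is silylated (TBSCl, Et3N, DMAP cat., CH2Cl2, 0 °C) to give the mono-silyl ether F2. The conventional three-component Prins cyclisation with Friedel–Crafts capture of F2, aldehyde 8 and arene 10 (BF3·OEt2, CH2Cl2, −78 to −20 °C) gives the all-equatorial tetrahydropyran silyl ether F3, the E-alkene placing the arm equatorial. NaH/MOMCl then gives the bis-MOM ether F4, pyridinium p-toluenesulfonate in MeOH frees the primary alcohol F5, and Dess–Martin oxidation gives 15 without an epimerisation.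

Step 5. Intermolecular acetalisation and oligomer formation may win over closure of the eight-membered ring, and the acetal may hydrolyse on isolation. Fallback, setting out from 5 (with 8 and 2) and coming back at 9: alkynol 5 is semihydrogenated (H2, Pd/CaCO3 poisoned with Pb(OAc)2, quinoline) to (3S)-1-[4-(TBSO)phenyl]hex-5-en-3-ol F6. Aldehyde 8 and allyl alcohol 2 give the diallyl acetal F7 (pyridinium p-toluenesulfonate, benzene, Dean–Stark). Transacetalisation of F7 with F6 gives the mixed allyl homoallyl acetal F8. Ring-closing metathesis with the second-generation Grubbs catalyst RuCl2(=CHPh)(PCy3)(H2IMes) (CH2Cl2, 40 °C, 0.002 M) then forms the C=C bond of the ring, necessarily cis, and gives 9.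

Step 15. The organocopper reagent may attack the hindered γ-carbon too slowly, so that direct α-substitution, loss of anti selectivity or reduction of the picolinate takes over. Fallback, setting out from 19 and coming back at 24: enone 19 is reduced with (R)-2-methyl-CBS-oxazaborolidine/catecholborane to the epimeric (1E,3S,5S)-allylic alcohol F9, which is acetylated (Ac2O, pyridine, DMAP) to the allylic acetate F10. Coupling of F10 with 4-(TBSO)phenylboronic acid under Pd(OAc)2/1,10-phenanthroline/AgSbF6 (1,2-dichloroethane, 40 °C) proceeds by acetate-directed carbopalladation and β-acetoxy elimination. This is γ-selective and transfers chirality in the syn sense, so it gives 24 with the same S benzylic centre.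

Further compounds
F1 | step 6 | (2E,5S)-7-[4-(TBSO)phenyl]hept-2-ene-1,5-diol | OC/C=C/C[C@@H](O)CCc1ccc(O[Si](C)(C)C(C)(C)C)cc1
F2 | step 6 | (2E,5S)-1-(TBSO)-7-[4-(TBSO)phenyl]hept-2-en-5-ol | CC(C)(C)[Si](C)(C)OC/C=C/C[C@@H](O)CCc1ccc(O[Si](C)(C)C(C)(C)C)cc1
F3 | step 6 | all-equatorial (2S,3R,4R,6S)-tetrahydropyran with C3 CH2OTBS and free ring A phenols | COc1cc(O)c([C@@H]2C[C@H](CCc3ccc(O[Si](C)(C)C(C)(C)C)cc3)O[C@H](c3ccc(O[Si](C)(C)C(C)(C)C)cc3)[C@H]2CO[Si](C)(C)C(C)(C)C)c(O)c1C(C)=O
F4 | step 6 | bis-MOM ether of F3 | COc1cc(OCOC)c([C@@H]2C[C@H](CCc3ccc(O[Si](C)(C)C(C)(C)C)cc3)O[C@H](c3ccc(O[Si](C)(C)C(C)(C)C)cc3)[C@H]2CO[Si](C)(C)C(C)(C)C)c(OCOC)c1C(C)=O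
F5 | step 6 | all-equatorial (2S,3R,4R,6S) primary alcohol (C3 epimer of 13) | COc1cc(OCOC)c([C@@H]2C[C@H](CCc3ccc(O[Si](C)(C)C(C)(C)C)cc3)O[C@H](c3ccc(O[Si](C)(C)C(C)(C)C)cc3)[C@H]2CO)c(OCOC)c1C(C)=O
F6 | step 5 | (3S)-1-[4-(TBSO)phenyl]hex-5-en-3-ol | C=CC[C@@H](O)CCc1ccc(O[Si](C)(C)C(C)(C)C)cc1
F7 | step 5 | 4-(TBSO)benzaldehyde diallyl acetal | C=CCOC(OCC=C)c1ccc(O[Si](C)(C)C(C)(C)C)cc1
F8 | step 5 | mixed allyl (3S)-hex-5-en-3-yl acetal of 4-(TBSO)benzaldehyde (acetal carbon: both epimers) | C=CCOC(O[C@H](CC=C)CCc1ccc(O[Si](C)(C)C(C)(C)C)cc1)c1ccc(O[Si](C)(C)C(C)(C)C)cc1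
F9 | step 15 | (1E,3S,5S)-allylic alcohol (carbinol epimer of 20) | COc1cc(OCOC)c([C@@H]2C[C@H](CCc3ccc(O[Si](C)(C)C(C)(C)C)cc3)O[C@H](c3ccc(O[Si](C)(C)C(C)(C)C)cc3)[C@H]2/C=C/[C@@H](O)C[C@@H](O[Si](C)(C)C(C)(C)C)CCc2ccc(O[Si](C)(C)C(C)(C)C)cc2)c(OCOC)c1C(C)=O
F10 | step 15 | (1E,3S,5S)-allylic acetate | COc1cc(OCOC)c([C@@H]2C[C@H](CCc3ccc(O[Si](C)(C)C(C)(C)C)cc3)O[C@H](c3ccc(O[Si](C)(C)C(C)(C)C)cc3)[C@H]2/C=C/[C@@H](OC(C)=O)C[C@@H](O[Si](C)(C)C(C)(C)C)CCc2ccc(O[Si](C)(C)C(C)(C)C)cc2)c(OCOC)c1C(C)=O
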